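Everything rests on cutting coumarin A at C8a–C4a and O1–C2, so that its benzene ring is assembled instead of substituted. The feature exploited is the para relation between O1 on C8a and the methoxy on C6, with the C7 oxygen adjacent. This is a hydroquinone monoether, onto which the four carbons of a 3-alkoxy-4-methoxycyclobutenone map as C8a, C8, C7 and C6. The precursor is such a cyclobutenone whose C4 carries an (E,E)-dienoate already bearing the scopoletin ether at the ester α-carbon. Heating it should trigger ring opening, 6π closure, aromatisation and lactonisation, closing both rings of coumarin A at once. The ester must lie cis to the chain; a Still–Gennari phosphonate sets this.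

Key step: step 8

Remark on stereochemistry: the target has no stereocentre. Every sp3 centre on the way is racemic and is erased later, so only C=C geometry has to be controlled. Coumarin A is the 7-hydroxy-3-aryloxy unit and coumarin B is the scopoletin-derived unit.
Remark on locants: in every cyclobutenone of the route the isopropoxy carbon is bonded directly to the quaternary carbon. That is C3 of the cyclobutenone, or locant 2 when the ring is named as a substituent. The isomer with the alkoxy group next to C=O would lead to an 8-alkoxycoumarin.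

Step 1
Reactants: 1 diisopropyl squarate
Product: 3 3-isopropoxycyclobut-3-ene-1,2-dione, via hydroxycyclobutenone 2 (not isolated)
Conditions: LiAlH(OtBu)3, THF, −78 → 0 °C, aq. HCl work-up; crude 2, conc. HCl (cat.), CH2Cl2, rt
Reagents that add atoms: water, O (supplies the new carbonyl oxygen; the C4 hydroxyl leaves as water)
Why: Chemoselective 1,2-hydride reduction by the bulky alkoxyaluminium hydride should stop at racemic carbinol 2, and the acid-catalysed squarate transposition (ionisation of the C4 hydroxyl, capture of the alkoxy-stabilised allyl cation by water at C2, loss of isopropanol) should give semisquarate 3.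

Step 2
Reactants: 4 3,3-diethoxyprop-1-yne
Product: 5 (E)-tributyl(3,3-diethoxyprop-1-en-1-yl)stannane
Conditions: Bu3SnH (slight excess), AIBN (cat.), neat, 90 °C; chromatography on Et3N-deactivated SiO2
Reagents that add atoms: tributyltin hydride, CCCC[SnH](CCCC)CCCC
Why: Radical chain hydrostannation places tin on the terminal carbon, and reversible addition of Bu3Sn radicals to the product should equilibrate the kinetic Z isomer to the more stable E-vinylstannane, any residual Z isomer being removed by chromatography.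

Step 3
Reactants: 5 (E)-tributyl(3,3-diethoxyprop-1-en-1-yl)stannane; 3 3-isopropoxycyclobut-3-ene-1,2-dione
Product: 8 rac-4-[(E)-3,3-diethoxyprop-1-en-1-yl]-3-isopropoxy-4-methoxycyclobut-2-en-1-one, via vinyllithium 6 (not isolated), via lithium alkoxide 7 (not isolated)
Conditions: n-BuLi, THF, −78 °C; cannulated into 3, THF, −78 °C; MeOTf, −78 → −20 °C; aq. NaHCO3
Reagents that add atoms: methyl trifluoromethanesulfonate, COS(=O)(=O)C(F)(F)F
Why: Tin–lithium exchange keeps the E geometry, the hard vinyllithium adds 1,2 to the ketone-like carbonyl next to the isopropoxy carbon rather than to the vinylogous-ester carbonyl, and the tertiary alkoxide is O-methylated in situ (Williamson-type trapping), the new quaternary centre being racemic and erased in step 8.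

Step 4
Reactants: 8 rac-4-[(E)-3,3-diethoxyprop-1-en-1-yl]-3-isopropoxy-4-methoxycyclobut-2-en-1-one
Product: 9 rac-(E)-3-(2-isopropoxy-1-methoxy-4-oxocyclobut-2-en-1-yl)prop-2-enal
Conditions: 10% aq. oxalic acid on SiO2, CH2Cl2, rt
Reagents that add atoms: water, O
Why: Acid-catalysed acetal hydrolysis, in which the allylic acetal ionises to a conjugated oxocarbenium ion under conditions far milder than those needed to ionise the C4 methoxy group or to hydrolyse the vinylogous ester, while the quaternary γ-carbon rules out dienol formation and alkene migration.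

Step 5
Reactants: 10 methyl bis(2,2,2-trifluoroethyl)phosphonoacetate
Product: 11 methyl 2-[bis(2,2,2-trifluoroethoxy)phosphoryl]-2-diazoacetate
Conditions: p-ABSA, DBU, MeCN, 0 °C → rt
Reagents that add atoms: 4-acetamidobenzenesulfonyl azide, CC(=O)Nc1ccc(cc1)S(=O)(=O)N=[N+]=[N-]
Why: Regitz diazo transfer, in which DBU deprotonates the doubly activated methylene (more acidic than in a dialkyl phosphonoacetate), the carbanion attacks the terminal azide nitrogen and the triazene collapses to the diazo compound and the sulfonamide.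

Step 6
Reactants: 11 methyl 2-[bis(2,2,2-trifluoroethoxy)phosphoryl]-2-diazoacetate; 12 scopoletin
Product: 13 rac-methyl 2-[bis(2,2,2-trifluoroethoxy)phosphoryl]-2-[(6-methoxy-2-oxo-2H-chromen-7-yl)oxy]acetate
Conditions: Rh2(OAc)4 (1 mol %), ClCH2CH2Cl, 83 °C, slow addition of 11
Reagents that add atoms: none
Why: Rhodium-carbenoid O–H insertion, a known entry to 2-aryloxyphosphonoacetates, in which the electrophilic acceptor/acceptor carbenoid should be captured by the free C7 phenol much faster than by the electron-poor C3=C4 bond or the arene of the coumarin, the new centre being racemic and becoming sp2 in step 7.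

Step 7
Reactants: 13 rac-methyl 2-[bis(2,2,2-trifluoroethoxy)phosphoryl]-2-[(6-methoxy-2-oxo-2H-chromen-7-yl)oxy]acetate; 9 rac-(E)-3-(2-isopropoxy-1-methoxy-4-oxocyclobut-2-en-1-yl)prop-2-enal
Product: 15 rac-methyl (2E,4E)-5-(2-isopropoxy-1-methoxy-4-oxocyclobut-2-en-1-yl)-2-[(6-methoxy-2-oxo-2H-chromen-7-yl)oxy]penta-2,4-dienoate, via potassium phosphonate carbanion 14 (not isolated)
Conditions: KN(SiMe3)2 (slightly less than 13), 18-crown-6, THF, −78 °C; then 9, −78 → −40 °C; aq. NH4Cl
Reagents that add atoms: none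
Why: Still–Gennari variant of the Horner–Wadsworth–Emmons olefination, in which the electron-poor bis(trifluoroethyl) phosphonate makes oxaphosphetane collapse faster than retro-addition, so the kinetic adduct is kept and the chain should end cis to CO2Me (2E by CIP, since OAr outranks the ester carbon), whereas a dialkyl phosphonate would drift to the trans-to-ester isomer that cannot lactonise; the aldehyde outcompetes the vinylogous-ester ketone, and the minor isomer is removed by chromatography.

Step 8
Reactants: 15 rac-methyl (2E,4E)-5-(2-isopropoxy-1-methoxy-4-oxocyclobut-2-en-1-yl)-2-[(6-methoxy-2-oxo-2H-chromen-7-yl)oxy]penta-2,4-dienoate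
Product: 19 7-isopropoxy-6-methoxy-3-[(6-methoxy-2-oxo-2H-chromen-7-yl)oxy]-2H-chromen-2-one, via dienylketene 16 (not isolated), via cyclohexadienone 17 (not isolated), via cis-hydroxycinnamate 18 (not isolated)
Conditions: p-xylene (0.01 M, degassed), 138 °C, Ar
Reagents that add atoms: none
Why: Thermal conrotatory 4π opening of the C1–C4 bond of the cyclobutenone gives dienylketene 16, the C4 methoxy donor rotating outward and the dienyl chain therefore inward, next to the ketene carbon. Disrotatory 6π electrocyclisation of the ketene C=C, the newly formed C3=C4 enol-ether bond and the first chain C=C forms C8a–C4a and closes benzene ring A as cyclohexadienone 17, which enolises to phenol 18; this is the Moore ring expansion of 4-alkenyl-4-alkoxycyclobutenones to hydroquinone monoethers. The new phenol sits cis to CO2Me across C3=C4 and closes pyranone ring A by 6-exo-trig acyl substitution (O1–C2) with loss of methanol, as cis-2-hydroxycinnamates do spontaneously. Cyclobutenone carbons C1, C2, C3 and C4 become C8a, C8, C7 and C6, so the oxygen pattern is transferred without any arene substitution. No stereocentre survives, since the racemic quaternary centre of 15 and the transient C4a centre of 17 are both erased. The selectivities needed are outward rotation of OMe (inherent donor torquoselectivity), 6π rather than 8π closure (the E C4=C5 bond holds the distal alkene out of reach of the ketene) and retention of the 2E geometry (set in step 7 and kept by a neutral, dilute, oxygen-free medium).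

Step 9
Reactants: 19 7-isopropoxy-6-methoxy-3-[(6-methoxy-2-oxo-2H-chromen-7-yl)oxy]-2H-chromen-2-one
Product: 21 7-hydroxy-6-methoxy-3-[(6-methoxy-2-oxo-2H-chromen-7-yl)oxy]-2H-chromen-2-one (CNP0312919.0), via aryloxydichloroborane 20 (not isolated)
Conditions: BCl3 (3–4 equiv), CH2Cl2, −78 → 0 °C; H2O
Reagents that add atoms: none
Why: Lewis-acid ether cleavage, in which BCl3 binds the ether oxygen and the secondary isopropyl group leaves by an SN1-like path as 2-chloropropane far faster than a methyl group can be displaced, so both methoxy groups, the diaryl ether and both lactones should survive, and aqueous work-up hydrolyses 20 to the free C7 phenol.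

Compound list
1 | diisopropyl squarate (3,4-diisopropoxycyclobut-3-ene-1,2-dione) | CC(C)OC1=C(OC(C)C)C(=O)C1=O | starting material
2 | rac-4-hydroxy-2,3-diisopropoxycyclobut-2-en-1-one | CC(C)OC1=C(OC(C)C)C(=O)C1O | intermediate
3 | 3-isopropoxycyclobut-3-ene-1,2-dione | CC(C)OC1=CC(=O)C1=O | intermediate
4 | 3,3-diethoxyprop-1-yne | C#CC(OCC)OCC | starting material
5 | (E)-tributyl(3,3-diethoxyprop-1-en-1-yl)stannane | CCCC[Sn](CCCC)(CCCC)/C=C/C(OCC)OCC | intermediate
6 | (E)-(3,3-diethoxyprop-1-en-1-yl)lithium | [Li]/C=C/C(OCC)OCC | intermediate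
7 | rac-lithium 1-[(E)-3,3-diethoxyprop-1-en-1-yl]-2-isopropoxy-4-oxocyclobut-2-en-1-olate | [Li+].[O-]C1(/C=C/C(OCC)OCC)C(=O)C=C1OC(C)C | intermediate
8 | rac-4-[(E)-3,3-diethoxyprop-1-en-1-yl]-3-isopropoxy-4-methoxycyclobut-2-en-1-one | COC1(/C=C/C(OCC)OCC)C(=O)C=C1OC(C)C | intermediate
9 | rac-(E)-3-(2-isopropoxy-1-methoxy-4-oxocyclobut-2-en-1-yl)prop-2-enal | COC1(/C=C/C=O)C(=O)C=C1OC(C)C | intermediate
10 | methyl bis(2,2,2-trifluoroethyl)phosphonoacetate | COC(=O)CP(=O)(OCC(F)(F)F)OCC(F)(F)F | starting material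
11 | methyl 2-[bis(2,2,2-trifluoroethoxy)phosphoryl]-2-diazoacetate | COC(=O)C(=[N+]=[N-])P(=O)(OCC(F)(F)F)OCC(F)(F)F | intermediate
12 | scopoletin (7-hydroxy-6-methoxy-2H-chromen-2-one) | COc1cc2ccc(=O)oc2cc1O | starting material
13 | rac-methyl 2-[bis(2,2,2-trifluoroethoxy)phosphoryl]-2-[(6-methoxy-2-oxo-2H-chromen-7-yl)oxy]acetate | COC(=O)C(Oc1cc2oc(=O)ccc2cc1OC)P(=O)(OCC(F)(F)F)OCC(F)(F)F | intermediate
14 | potassium salt of the α-carbanion of 13 | [K+].COC(=O)[C-](Oc1cc2oc(=O)ccc2cc1OC)P(=O)(OCC(F)(F)F)OCC(F)(F)F | intermediate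
15 | rac-methyl (2E,4E)-5-(2-isopropoxy-1-methoxy-4-oxocyclobut-2-en-1-yl)-2-[(6-methoxy-2-oxo-2H-chromen-7-yl)oxy]penta-2,4-dienoate | COC1(/C=C/C=C(/Oc2cc3oc(=O)ccc3cc2OC)C(=O)OC)C(=O)C=C1OC(C)C | intermediate
16 | methyl (2E,4E,6Z)-7-isopropoxy-6-methoxy-2-[(6-methoxy-2-oxo-2H-chromen-7-yl)oxy]-9-oxonona-2,4,6,8-tetraenoate (dienylketene) | O=C=C/C(OC(C)C)=C(OC)\C=C\C=C(\Oc1cc2oc(=O)ccc2cc1OC)C(=O)OC | intermediate
17 | rac-methyl (E)-3-(4-isopropoxy-3-methoxy-6-oxocyclohexa-2,4-dien-1-yl)-2-[(6-methoxy-2-oxo-2H-chromen-7-yl)oxy]acrylate | O=C1C=C(OC(C)C)C(OC)=CC1/C=C(/Oc2cc3oc(=O)ccc3cc2OC)C(=O)OC | intermediate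
18 | methyl (E)-3-(2-hydroxy-4-isopropoxy-5-methoxyphenyl)-2-[(6-methoxy-2-oxo-2H-chromen-7-yl)oxy]acrylate (aryl cis to ester) | Oc1cc(OC(C)C)c(OC)cc1/C=C(/Oc2cc3oc(=O)ccc3cc2OC)C(=O)OC | intermediate
19 | 7-isopropoxy-6-methoxy-3-[(6-methoxy-2-oxo-2H-chromen-7-yl)oxy]-2H-chromen-2-one | COc1cc2cc(Oc3cc4oc(=O)ccc4cc3OC)c(=O)oc2cc1OC(C)C | intermediate
20 | dichloro{[6-methoxy-3-[(6-methoxy-2-oxo-2H-chromen-7-yl)oxy]-2-oxo-2H-chromen-7-yl]oxy}borane | COc1cc2cc(Oc3cc4oc(=O)ccc4cc3OC)c(=O)oc2cc1OB(Cl)Cl | intermediate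
21 | 7-hydroxy-6-methoxy-3-[(6-methoxy-2-oxo-2H-chromen-7-yl)oxy]-2H-chromen-2-one | COc1cc2cc(Oc3cc4oc(=O)ccc4cc3OC)c(=O)oc2cc1O | target

Total step count: 9.
Longest linear sequence: 6 steps (steps 1, 3, 4, 7, 8 and 9 from 1; the branch from 4 through step 2 is equally long).

Steps most likely to fail

Step 8.
- **Risk:** The dienylketene may be lost to oligomerisation. It may close sluggishly onto an acceptor-substituted triene. Heat may also scramble the C2=C3 geometry so that lactonisation stalls.
- **Fallback (sets out from 8 and 12, comes back at 19):** Ring A is still made by ring expansion, but on the simple acetal, and the pyranone is closed by a classical condensation.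
- **Aldehyde partner:** Heating 8 in xylene should pass through the dienylketene (3Z,5E)-7,7-diethoxy-3-isopropoxy-4-methoxyhepta-1,3,5-trien-1-one F1 and the cyclohexadienone rac-6-(diethoxymethyl)-3-isopropoxy-4-methoxycyclohexa-2,4-dien-1-one F2 to the phenol 2-(diethoxymethyl)-5-isopropoxy-4-methoxyphenol F3. Dilute acid then converts F3 into 2-hydroxy-4-isopropoxy-5-methoxybenzaldehyde F4.
- **Acid partner:** Scopoletin 12 is alkylated with tert-butyl bromoacetate and K2CO3 to tert-butyl [(6-methoxy-2-oxo-2H-chromen-7-yl)oxy]acetate F5. TFA then frees [(6-methoxy-2-oxo-2H-chromen-7-yl)oxy]acetic acid F6.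
- **Closure:** Perkin–Oglialoro condensation of F4 with F6 (Ac2O, Et3N, 120 °C) runs through the aryl ester. The intramolecular aldol–dehydration can therefore only deliver the lactone, which is 19.

Step 7.
- **Risk:** Kinetic control in the olefination may be insufficient, the chain ending trans to the ester. From that geometry the later phenol cannot reach the carbonyl.
- **Fallback (sets out from 9 and 13, comes back at 19):** The geometry is no longer demanded of the olefination but is corrected photochemically once ring A exists.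
- **Thermolysis of the mixture:** The olefination product, whatever its composition, is heated as in step 8. Its 2Z component is rac-methyl (2Z,4E)-5-(2-isopropoxy-1-methoxy-4-oxocyclobut-2-en-1-yl)-2-[(6-methoxy-2-oxo-2H-chromen-7-yl)oxy]penta-2,4-dienoate F7. It should run through the dienylketene methyl (2Z,4E,6Z)-7-isopropoxy-6-methoxy-2-[(6-methoxy-2-oxo-2H-chromen-7-yl)oxy]-9-oxonona-2,4,6,8-tetraenoate F8 and the cyclohexadienone rac-methyl (Z)-3-(4-isopropoxy-3-methoxy-6-oxocyclohexa-2,4-dien-1-yl)-2-[(6-methoxy-2-oxo-2H-chromen-7-yl)oxy]acrylate F9. The end point is the open hydroxy ester methyl (Z)-3-(2-hydroxy-4-isopropoxy-5-methoxyphenyl)-2-[(6-methoxy-2-oxo-2H-chromen-7-yl)oxy]acrylate F10.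
- **Photochemical correction:** Irradiation of F10 at 365 nm in dilute, degassed MeCN isomerises the C=C bond, as in the known photolactonisation of trans-2-hydroxycinnamates. The cis isomer 18 is drained irreversibly into 19, and high dilution suppresses [2+2] dimerisation of the coumarins.

Step 4.
- **Risk:** The acid may not discriminate. Ionisation of the C4 methoxy group or hydrolysis of the vinylogous ester, meaning loss of the quaternary centre, would then compete with acetal cleavage.
- **Fallback (sets out from 3, comes back at 9):** The aldehyde is reached by oxidation instead of hydrolysis, so no acid is needed.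
- **Nucleophile and addition:** Commercial tert-butyldimethyl(prop-2-yn-1-yloxy)silane is hydrostannylated as in step 2 to (E)-tert-butyldimethyl{[3-(tributylstannyl)prop-2-en-1-yl]oxy}silane F11. n-BuLi converts it into (E)-{3-[(tert-butyldimethylsilyl)oxy]prop-1-en-1-yl}lithium F12. Addition to 3 gives rac-lithium 1-{(E)-3-[(tert-butyldimethylsilyl)oxy]prop-1-en-1-yl}-2-isopropoxy-4-oxocyclobut-2-en-1-olate F13. MeOTf then gives rac-4-{(E)-3-[(tert-butyldimethylsilyl)oxy]prop-1-en-1-yl}-3-isopropoxy-4-methoxycyclobut-2-en-1-one F14.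
- **Unmasking:** Et3N·3HF in THF frees rac-4-[(E)-3-hydroxyprop-1-en-1-yl]-3-isopropoxy-4-methoxycyclobut-2-en-1-one F15. MnO2 in CH2Cl2 oxidises the allylic alcohol to 9.

Further compounds
F1 | step 8 | (3Z,5E)-7,7-diethoxy-3-isopropoxy-4-methoxyhepta-1,3,5-trien-1-one | O=C=C/C(OC(C)C)=C(OC)\C=C\C(OCC)OCC
F2 | step 8 | rac-6-(diethoxymethyl)-3-isopropoxy-4-methoxycyclohexa-2,4-dien-1-one | O=C1C=C(OC(C)C)C(OC)=CC1C(OCC)OCC
F3 | step 8 | 2-(diethoxymethyl)-5-isopropoxy-4-methoxyphenol | CCOC(OCC)c1cc(OC)c(OC(C)C)cc1O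
F4 | step 8 | 2-hydroxy-4-isopropoxy-5-methoxybenzaldehyde | O=Cc1cc(OC)c(OC(C)C)cc1O
F5 | step 8 | tert-butyl [(6-methoxy-2-oxo-2H-chromen-7-yl)oxy]acetate | CC(C)(C)OC(=O)COc1cc2oc(=O)ccc2cc1OC
F6 | step 8 | [(6-methoxy-2-oxo-2H-chromen-7-yl)oxy]acetic acid | OC(=O)COc1cc2oc(=O)ccc2cc1OC
F7 | step 7 | rac-methyl (2Z,4E)-5-(2-isopropoxy-1-methoxy-4-oxocyclobut-2-en-1-yl)-2-[(6-methoxy-2-oxo-2H-chromen-7-yl)oxy]penta-2,4-dienoate | COC1(/C=C/C=C(\Oc2cc3oc(=O)ccc3cc2OC)C(=O)OC)C(=O)C=C1OC(C)C
F8 | step 7 | methyl (2Z,4E,6Z)-7-isopropoxy-6-methoxy-2-[(6-methoxy-2-oxo-2H-chromen-7-yl)oxy]-9-oxonona-2,4,6,8-tetraenoate | O=C=C/C(OC(C)C)=C(OC)\C=C\C=C(/Oc1cc2oc(=O)ccc2cc1OC)C(=O)OC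
F9 | step 7 | rac-methyl (Z)-3-(4-isopropoxy-3-methoxy-6-oxocyclohexa-2,4-dien-1-yl)-2-[(6-methoxy-2-oxo-2H-chromen-7-yl)oxy]acrylate | O=C1C=C(OC(C)C)C(OC)=CC1/C=C(\Oc2cc3oc(=O)ccc3cc2OC)C(=O)OC
F10 | step 7 | methyl (Z)-3-(2-hydroxy-4-isopropoxy-5-methoxyphenyl)-2-[(6-methoxy-2-oxo-2H-chromen-7-yl)oxy]acrylate | Oc1cc(OC(C)C)c(OC)cc1/C=C(\Oc2cc3oc(=O)ccc3cc2OC)C(=O)OC
F11 | step 4 | (E)-tert-butyldimethyl{[3-(tributylstannyl)prop-2-en-1-yl]oxy}silane | CCCC[Sn](CCCC)(CCCC)/C=C/CO[Si](C)(C)C(C)(C)C
F12 | step 4 | (E)-{3-[(tert-butyldimethylsilyl)oxy]prop-1-en-1-yl}lithium | [Li]/C=C/CO[Si](C)(C)C(C)(C)C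
F13 | step 4 | rac-lithium 1-{(E)-3-[(tert-butyldimethylsilyl)oxy]prop-1-en-1-yl}-2-isopropoxy-4-oxocyclobut-2-en-1-olate | [Li+].[O-]C1(/C=C/CO[Si](C)(C)C(C)(C)C)C(=O)C=C1OC(C)C
F14 | step 4 | rac-4-{(E)-3-[(tert-butyldimethylsilyl)oxy]prop-1-en-1-yl}-3-isopropoxy-4-methoxycyclobut-2-en-1-one | COC1(/C=C/CO[Si](C)(C)C(C)(C)C)C(=O)C=C1OC(C)C
F15 | step 4 | rac-4-[(E)-3-hydroxyprop-1-en-1-yl]-3-isopropoxy-4-methoxycyclobut-2-en-1-one | COC1(/C=C/CO)C(=O)C=C1OC(C)C
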